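**Retrosynthetic overview**

- The target is (+)-catechin-(4α→6)-(+)-catechin-(4α→6)-(−)-epicatechin. Both interflavan C4–C6 bonds are cut to a C4 cation donor and a nucleophile whose C8 is capped with bromine; the lower bond is made first, then the upper one.
- All three flavan units come from one 8-bromo-2H-chromene-3-carbaldehyde. Its formyl carbon is exchanged for the C3 oxygen by Baeyer–Villiger 1,2-shifts (C3 migrates from carbon to oxygen): on the saturated 2,3-trans aldehyde for the two catechin units, on the enal (then ketone reduction) for the epicatechin unit.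
- Ring C is closed by an amine-catalysed oxa-Michael/aldol condensation of a salicylaldehyde with a cinnamaldehyde; this sets C2.
- Ring A comes from resorcinol dibenzyl ether (formylation, C–H hydroxylation, bromination) and ring B from catechol dibenzyl ether (bromination, Heck reaction).
- Ring order: ring C of each unit first, then union lower–middle, then upper, then global hydrogenolysis.

Assumption: the (S)-diphenylprolinol silyl ether gives the 2R chromene (attack on the iminium face away from the CPh2OTMS group); if the sense proves opposite, its enantiomer is used.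

**Route**

Step 1
Reactants: 1 1,3-bis(benzyloxy)benzene
Product: 2 2,4-bis(benzyloxy)benzaldehyde
Conditions: POCl3, DMF, 0 to 70 °C; then H2O
Reagents that add atoms: N,N-dimethylformamide CN(C)C=O; water O
Why: Vilsmeier–Haack formylation goes to C4, para to one ether oxygen and ortho to the other, while the hindered position between the two oxygens stays free.

Step 2
Reactants: 2 2,4-bis(benzyloxy)benzaldehyde
Product: 3 4,6-bis(benzyloxy)-2-hydroxybenzaldehyde
Conditions: Pd(OAc)2 (10 mol %), 4-chloroanthranilic acid (50 mol %), 1-fluoro-2,4,6-trimethylpyridinium triflate (1.5 equiv), p-TsOH·H2O, ClCH2CH2Cl, 90 °C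
Reagents that add atoms: water O
Why: Palladium-catalysed ortho C–H hydroxylation with a transient imine directing group places the third ring A oxygen at the only free position ortho to the aldehyde, meta to both benzyloxy groups.

Step 3
Reactants: 3 4,6-bis(benzyloxy)-2-hydroxybenzaldehyde
Product: 4 4,6-bis(benzyloxy)-3-bromo-2-hydroxybenzaldehyde
Conditions: NBS (1.0 equiv), i-Pr2NH (10 mol %), CH2Cl2, 0 °C
Reagents that add atoms: N-bromosuccinimide O=C1CCC(=O)N1Br
Why: Amine-mediated ortho-selective electrophilic bromination of the phenol takes the position between OH and OBn (the later C8) and leaves the more hindered position between the two benzyloxy groups (the later C6) free.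

Step 4
Reactants: 5 1,2-bis(benzyloxy)benzene
Product: 6 1,2-bis(benzyloxy)-4-bromobenzene
Conditions: NBS (1.05 equiv), MeCN, rt
Reagents that add atoms: N-bromosuccinimide O=C1CCC(=O)N1Br
Why: Electrophilic aromatic bromination occurs para to an ether oxygen, which is the only unhindered activated position.

Step 5
Reactants: 6 1,2-bis(benzyloxy)-4-bromobenzene; 7 3,3-dimethoxyprop-1-ene
Product: 9 (E)-3-[3,4-bis(benzyloxy)phenyl]prop-2-enal, via dimethyl acetal 8 (not isolated)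
Conditions: Pd(OAc)2 (3 mol %), n-Bu4NOAc, K2CO3, KCl, DMF, 90 °C; then 2 M HCl, rt
Reagents that add atoms: water O
Why: Heck reaction at the terminal alkene carbon gives the E-styryl acetal, and acid hydrolysis of the acetal releases the cinnamaldehyde.

Step 6
Reactants: 4 4,6-bis(benzyloxy)-3-bromo-2-hydroxybenzaldehyde; 9 (E)-3-[3,4-bis(benzyloxy)phenyl]prop-2-enal
Product: 10 (2R)-5,7-bis(benzyloxy)-2-[3,4-bis(benzyloxy)phenyl]-8-bromo-2H-chromene-3-carbaldehyde
Conditions: (S)-α,α-diphenylprolinol trimethylsilyl ether (20 mol %), 2-nitrobenzoic acid (20 mol %), 4 Å molecular sieves, toluene, rt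
Reagents that add atoms: none
Why: Amine-catalysed domino oxa-Michael/aldol condensation (iminium then enamine activation) closes ring C; the phenol oxygen adds to the β-carbon of the E-iminium from the face away from the CPh2OTMS group, which sets C2 as R, and loss of water makes the ring closure irreversible.

Step 7
Reactants: 10 (2R)-5,7-bis(benzyloxy)-2-[3,4-bis(benzyloxy)phenyl]-8-bromo-2H-chromene-3-carbaldehyde
Product: 12 (2S,3S)-5,7-bis(benzyloxy)-2-[3,4-bis(benzyloxy)phenyl]-8-bromochromane-3-carbaldehyde (2,3-trans), via cis aldehyde 11 (not isolated)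
Conditions: Hantzsch ester (diethyl 2,6-dimethyl-1,4-dihydropyridine-3,5-dicarboxylate, 1.2 equiv), dibenzylammonium trifluoroacetate (20 mol %), THF, 40 °C; then DBU (0.3 equiv), CH2Cl2, rt
Reagents that add atoms: none
Why: Iminium-mediated conjugate transfer hydrogenation delivers hydride to C4, and DBU then epimerises the enolisable C3 to the more stable diequatorial 2,3-trans aldehyde while C2 is untouched (its descriptor changes only through priorities).

Step 8
Reactants: 12 (2S,3S)-5,7-bis(benzyloxy)-2-[3,4-bis(benzyloxy)phenyl]-8-bromochromane-3-carbaldehyde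
Product: 14 (2R,3S)-5,7-bis(benzyloxy)-2-[3,4-bis(benzyloxy)phenyl]-8-bromochroman-3-ol (8-bromo-tetra-O-benzyl-(+)-catechin), via formate 13 (not isolated)
Conditions: mCPBA (1.3 equiv), CH2Cl2, 0 °C to rt; then K2CO3 (0.2 equiv), MeOH, 0 °C
Reagents that add atoms: mCPBA O=C(OO)c1cccc(Cl)c1
Why: Baeyer–Villiger oxidation: in the Criegee adduct the secondary carbon C3 shifts from the formyl carbon to oxygen with retention, so the 2,3-trans aldehyde becomes the 2,3-trans formate and, after methanolysis, the (3S) alcohol.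

Step 9
Reactants: 14 (2R,3S)-5,7-bis(benzyloxy)-2-[3,4-bis(benzyloxy)phenyl]-8-bromochroman-3-ol
Product: 15 (2R,3S)-5,7-bis(benzyloxy)-2-[3,4-bis(benzyloxy)phenyl]-6,8-dibromochroman-3-ol
Conditions: NBS (1.05 equiv), CH2Cl2, 0 °C to rt
Reagents that add atoms: N-bromosuccinimide O=C1CCC(=O)N1Br
Why: Electrophilic bromination takes the last free ring A position (C6), so the upper unit has no nucleophilic site left.

Step 10
Reactants: 10 (2R)-5,7-bis(benzyloxy)-2-[3,4-bis(benzyloxy)phenyl]-8-bromo-2H-chromene-3-carbaldehyde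
Product: 17 (2R)-5,7-bis(benzyloxy)-2-[3,4-bis(benzyloxy)phenyl]-8-bromochroman-3-one, via enol formate 16 (not isolated)
Conditions: mCPBA (1.1 equiv), CH2Cl2, 0 °C; then KHCO3, MeOH/THF, 0 °C
Reagents that add atoms: mCPBA O=C(OO)c1cccc(Cl)c1
Why: Baeyer–Villiger oxidation of the enal: the electron-rich vinylic carbon C3 shifts from the formyl carbon to oxygen to give the enol formate, whose mild methanolysis unmasks the C3 ketone without touching C2.

Step 11
Reactants: 17 (2R)-5,7-bis(benzyloxy)-2-[3,4-bis(benzyloxy)phenyl]-8-bromochroman-3-one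
Product: 18 (2R,3R)-5,7-bis(benzyloxy)-2-[3,4-bis(benzyloxy)phenyl]-8-bromochroman-3-ol (8-bromo-tetra-O-benzyl-(−)-epicatechin)
Conditions: LiBH(s-Bu)3, LiBr, THF, −78 °C
Reagents that add atoms: none
Why: The bulky hydride attacks the ketone from the face opposite the C2 aryl group and gives the 2,3-cis (3R) alcohol, the established outcome for benzylated flavan-3-ones.

Step 12
Reactants: 14 (2R,3S)-5,7-bis(benzyloxy)-2-[3,4-bis(benzyloxy)phenyl]-8-bromochroman-3-ol; 18 (2R,3R)-5,7-bis(benzyloxy)-2-[3,4-bis(benzyloxy)phenyl]-8-bromochroman-3-ol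
Product: 20 8-bromo-tetra-O-benzyl-(+)-catechin-(4α→6)-8-bromo-tetra-O-benzyl-(−)-epicatechin, via aryl ether 19 (not isolated)
Conditions: 14, DDQ (1.1 equiv), 4 Å molecular sieves, CH2Cl2, rt; then 18 (3 equiv), TMSOTf (0.2 equiv), −78 to −40 °C
Reagents that add atoms: none
Why: Proposed new method: DDQ abstracts hydride from C4 of 14 (cation stabilised by the three ring A oxygens) and the ion pair collapses to aryl ether 19, which TMSOTf re-ionises so that the cation is trapped by C6 of 18 (C8 blocked by bromine, excess 18 suppressing self-condensation) from the α face trans to the 3-OH, forming the 4α→6 bond in one pot; the closest known reactions are DDQ oxidation of benzylated flavan-3-ols to isolated 4-alkoxy ethers followed by Lewis acid coupling, and DDQ cross-dehydrogenative coupling of benzylic ethers with arenes.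

Step 13
Reactants: 15 (2R,3S)-5,7-bis(benzyloxy)-2-[3,4-bis(benzyloxy)phenyl]-6,8-dibromochroman-3-ol; 20 8-bromo-tetra-O-benzyl-(+)-catechin-(4α→6)-8-bromo-tetra-O-benzyl-(−)-epicatechin
Product: 22 6,8-dibromo-tetra-O-benzyl-(+)-catechin-(4α→6)-8-bromo-tetra-O-benzyl-(+)-catechin-(4α→6)-8-bromo-tetra-O-benzyl-(−)-epicatechin, via aryl ether 21 (not isolated)
Conditions: 15 (1.6 equiv), DDQ (1.7 equiv), 4 Å molecular sieves, CH2Cl2, rt; then 20 (1.0 equiv), TMSOTf (0.2 equiv), −78 to −30 °C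
Reagents that add atoms: none
Why: Proposed new method: the same one-pot DDQ hydride abstraction and TMSOTf re-ionisation as in step 12 generates the C4 cation of the fully capped upper unit, which can only be trapped by the single free ring A position of 20 (C6 of the middle unit) from the α face, giving the second 4α→6 bond; the closest known reactions are the two-stage DDQ/alcohol oxidation plus Lewis acid coupling and DDQ cross-dehydrogenative arylation of benzylic ethers.

Step 14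
Reactants: 22 6,8-dibromo-tetra-O-benzyl-(+)-catechin-(4α→6)-8-bromo-tetra-O-benzyl-(+)-catechin-(4α→6)-8-bromo-tetra-O-benzyl-(−)-epicatechin
Product: 23 (+)-catechin-(4α→6)-(+)-catechin-(4α→6)-(−)-epicatechin (CNP0163146.3)
Conditions: H2 (1 atm), Pd(OH)2/C, Et3N, THF/MeOH/H2O, rt
Reagents that add atoms: none
Why: Hydrogenolysis removes the twelve benzyl ethers and the four aryl bromides in one operation without touching any stereocentre.

**Compound list**

1 | 1,3-bis(benzyloxy)benzene | c1ccc(cc1)COc1cccc(OCc2ccccc2)c1 | starting material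
2 | 2,4-bis(benzyloxy)benzaldehyde | O=Cc1ccc(OCc2ccccc2)cc1OCc1ccccc1 | intermediate
3 | 4,6-bis(benzyloxy)-2-hydroxybenzaldehyde | O=Cc1c(O)cc(OCc2ccccc2)cc1OCc1ccccc1 | intermediate
4 | 4,6-bis(benzyloxy)-3-bromo-2-hydroxybenzaldehyde | O=Cc1c(O)c(Br)c(OCc2ccccc2)cc1OCc1ccccc1 | intermediate
5 | 1,2-bis(benzyloxy)benzene | c1ccc(cc1)COc1ccccc1OCc1ccccc1 | starting material
6 | 1,2-bis(benzyloxy)-4-bromobenzene | Brc1ccc(OCc2ccccc2)c(OCc2ccccc2)c1 | intermediate
7 | 3,3-dimethoxyprop-1-ene (acrolein dimethyl acetal) | C=CC(OC)OC | starting material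
8 | (E)-1,2-bis(benzyloxy)-4-(3,3-dimethoxyprop-1-enyl)benzene | COC(OC)/C=C/c1ccc(OCc2ccccc2)c(OCc2ccccc2)c1 | intermediate
9 | (E)-3-[3,4-bis(benzyloxy)phenyl]prop-2-enal | O=C/C=C/c1ccc(OCc2ccccc2)c(OCc2ccccc2)c1 | intermediate
10 | (2R)-5,7-bis(benzyloxy)-2-[3,4-bis(benzyloxy)phenyl]-8-bromo-2H-chromene-3-carbaldehyde | c1c(OCc3ccccc3)c(Br)c2c(c1OCc1ccccc1)C=C(C=O)[C@@H](c1ccc(OCc3ccccc3)c(OCc3ccccc3)c1)O2 | intermediate
11 | (2S,3R)-5,7-bis(benzyloxy)-2-[3,4-bis(benzyloxy)phenyl]-8-bromochromane-3-carbaldehyde (2,3-cis) | c1c(OCc3ccccc3)c(Br)c2c(c1OCc1ccccc1)C[C@@H](C=O)[C@@H](c1ccc(OCc3ccccc3)c(OCc3ccccc3)c1)O2 | intermediate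
12 | (2S,3S)-5,7-bis(benzyloxy)-2-[3,4-bis(benzyloxy)phenyl]-8-bromochromane-3-carbaldehyde (2,3-trans) | c1c(OCc3ccccc3)c(Br)c2c(c1OCc1ccccc1)C[C@H](C=O)[C@@H](c1ccc(OCc3ccccc3)c(OCc3ccccc3)c1)O2 | intermediate
13 | (2R,3S)-5,7-bis(benzyloxy)-2-[3,4-bis(benzyloxy)phenyl]-8-bromochroman-3-yl formate | c1c(OCc3ccccc3)c(Br)c2c(c1OCc1ccccc1)C[C@H](OC=O)[C@@H](c1ccc(OCc3ccccc3)c(OCc3ccccc3)c1)O2 | intermediate
14 | (2R,3S)-5,7-bis(benzyloxy)-2-[3,4-bis(benzyloxy)phenyl]-8-bromochroman-3-ol | c1c(OCc3ccccc3)c(Br)c2c(c1OCc1ccccc1)C[C@H](O)[C@@H](c1ccc(OCc3ccccc3)c(OCc3ccccc3)c1)O2 | intermediate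
15 | (2R,3S)-5,7-bis(benzyloxy)-2-[3,4-bis(benzyloxy)phenyl]-6,8-dibromochroman-3-ol | Brc1c(OCc3ccccc3)c(Br)c2c(c1OCc1ccccc1)C[C@H](O)[C@@H](c1ccc(OCc3ccccc3)c(OCc3ccccc3)c1)O2 | intermediate
16 | (2R)-5,7-bis(benzyloxy)-2-[3,4-bis(benzyloxy)phenyl]-8-bromo-2H-chromen-3-yl formate | c1c(OCc3ccccc3)c(Br)c2c(c1OCc1ccccc1)C=C(OC=O)[C@@H](c1ccc(OCc3ccccc3)c(OCc3ccccc3)c1)O2 | intermediate
17 | (2R)-5,7-bis(benzyloxy)-2-[3,4-bis(benzyloxy)phenyl]-8-bromochroman-3-one | c1c(OCc3ccccc3)c(Br)c2c(c1OCc1ccccc1)CC(=O)[C@@H](c1ccc(OCc3ccccc3)c(OCc3ccccc3)c1)O2 | intermediate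
18 | (2R,3R)-5,7-bis(benzyloxy)-2-[3,4-bis(benzyloxy)phenyl]-8-bromochroman-3-ol | c1c(OCc3ccccc3)c(Br)c2c(c1OCc1ccccc1)C[C@@H](O)[C@@H](c1ccc(OCc3ccccc3)c(OCc3ccccc3)c1)O2 | intermediate
19 | 4β-(2,3-dichloro-5,6-dicyano-4-hydroxyphenoxy) ether of 14 (2,3-trans, 3,4-cis; drawn as the expected epimer, either epimer gives the same cation) | c1ccccc1COc1cc(OCc3ccccc3)c2c(c1Br)O[C@H](c1ccc(OCc3ccccc3)c(OCc3ccccc3)c1)[C@@H](O)[C@H]2Oc1c(Cl)c(Cl)c(O)c(C#N)c1C#N | intermediate
20 | 8-bromo-5,7,3',4'-tetra-O-benzyl-(+)-catechin-(4α→6)-8-bromo-5,7,3',4'-tetra-O-benzyl-(−)-epicatechin | c1c(OCc4ccccc4)c(Br)c2c(c1OCc1ccccc1)[C@@H](c1c(OCc4ccccc4)c(Br)c3c(c1OCc1ccccc1)C[C@@H](O)[C@@H](c1ccc(OCc4ccccc4)c(OCc4ccccc4)c1)O3)[C@H](O)[C@@H](c1ccc(OCc4ccccc4)c(OCc4ccccc4)c1)O2 | intermediate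
21 | 4β-(2,3-dichloro-5,6-dicyano-4-hydroxyphenoxy) ether of 15 (2,3-trans, 3,4-cis; drawn as the expected epimer) | c1ccccc1COc1c(Br)c(OCc3ccccc3)c2c(c1Br)O[C@H](c1ccc(OCc3ccccc3)c(OCc3ccccc3)c1)[C@@H](O)[C@H]2Oc1c(Cl)c(Cl)c(O)c(C#N)c1C#N | intermediate
22 | 6,8-dibromo-5,7,3',4'-tetra-O-benzyl-(+)-catechin-(4α→6)-8-bromo-5,7,3',4'-tetra-O-benzyl-(+)-catechin-(4α→6)-8-bromo-5,7,3',4'-tetra-O-benzyl-(−)-epicatechin | c1ccccc1COc1c(Br)c(OCc4ccccc4)c2c(c1Br)O[C@H](c1ccc(OCc4ccccc4)c(OCc4ccccc4)c1)[C@@H](O)[C@@H]2c1c(OCc4ccccc4)c(Br)c2c(c1OCc1ccccc1)[C@@H](c1c(OCc4ccccc4)c(Br)c3c(c1OCc1ccccc1)C[C@@H](O)[C@@H](c1ccc(OCc4ccccc4)c(OCc4ccccc4)c1)O3)[C@H](O)[C@@H](c1ccc(OCc4ccccc4)c(OCc4ccccc4)c1)O2 | intermediate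
23 | (+)-catechin-(4α→6)-(+)-catechin-(4α→6)-(−)-epicatechin (CNP0163146.3) | Oc1cc(O)c2c(c1)O[C@H](c1ccc(O)c(O)c1)[C@@H](O)[C@@H]2c1c(O)cc2c(c1O)[C@@H](c1c(O)cc3c(c1O)C[C@@H](O)[C@@H](c1ccc(O)c(O)c1)O3)[C@H](O)[C@@H](c1ccc(O)c(O)c1)O2 | target

**Totals and risks**

Total step count: 14. Longest linear sequence: 9 steps (1, 2, 3, 6, 7, 8, 9, 13, 14).

The three steps most likely to fail:

- Step 2 (C–H hydroxylation of an electron-rich, benzyl-protected aldehyde under acidic oxidative conditions). The fallback sets out from 2 and returns at 3. Aldehyde 2 is condensed with O-methylhydroxylamine hydrochloride and pyridine to (E)-2,4-bis(benzyloxy)benzaldehyde O-methyl oxime F1. Oxime-ether-directed acetoxylation with Pd(OAc)2 and PhI(OAc)2 in AcOH/Ac2O then functionalises the only free ortho C–H and gives 3,5-bis(benzyloxy)-2-[(E)-(methoxyimino)methyl]phenyl acetate F2. Aqueous HCl with excess formaldehyde in THF removes the acetate and exchanges off the oxime to give 3.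

- Step 8 (Baeyer–Villiger oxidation of the saturated aldehyde, where hydrogen migration to the carboxylic acid can compete with migration of C3). The fallback sets out from 12 and returns at 14. MeMgBr in THF at −78 °C adds to 12 to give the 2,3-trans secondary alcohol 1-[5,7-bis(benzyloxy)-2-(3,4-bis(benzyloxy)phenyl)-8-bromochroman-3-yl]ethanol F3 (carbinol epimers). Dess–Martin periodinane oxidises it to the methyl ketone 1-[(2S,3S)-5,7-bis(benzyloxy)-2-(3,4-bis(benzyloxy)phenyl)-8-bromochroman-3-yl]ethanone F4. Baeyer–Villiger oxidation of this ketone with mCPBA, in which the secondary carbon migrates in preference to methyl with retention, gives (2R,3S)-5,7-bis(benzyloxy)-2-[3,4-bis(benzyloxy)phenyl]-8-bromochroman-3-yl acetate F5. K2CO3 in MeOH then gives 14.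

- Step 12 (the proposed one-pot oxidative coupling; step 13 uses the same method). The fallback uses the known two-stage sequence, sets out from 14 and returns at 20. DDQ oxidation of 14 in CH2Cl2 in the presence of 2-ethoxyethanol gives the isolated ether (2R,3S,4S)-5,7-bis(benzyloxy)-2-[3,4-bis(benzyloxy)phenyl]-8-bromo-4-(2-ethoxyethoxy)chroman-3-ol F6. TMSOTf-catalysed condensation of this ether with excess 18 at −78 °C (the established 4→6 coupling with a bromine cap on C8) gives 20. The same relay from 15 goes through (2R,3S,4S)-5,7-bis(benzyloxy)-2-[3,4-bis(benzyloxy)phenyl]-6,8-dibromo-4-(2-ethoxyethoxy)chroman-3-ol F7, which is condensed with 20 under TMSOTf and rejoins the route at 22.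

**Further compounds**

F1 | step 2 | (E)-2,4-bis(benzyloxy)benzaldehyde O-methyl oxime | CO/N=C/c1ccc(OCc2ccccc2)cc1OCc1ccccc1
F2 | step 2 | 3,5-bis(benzyloxy)-2-[(E)-(methoxyimino)methyl]phenyl acetate | CO/N=C/c1c(OC(C)=O)cc(OCc2ccccc2)cc1OCc1ccccc1
F3 | step 8 | 1-[5,7-bis(benzyloxy)-2-(3,4-bis(benzyloxy)phenyl)-8-bromochroman-3-yl]ethanol (2,3-trans as in 12, carbinol epimers) | c1c(OCc3ccccc3)c(Br)c2c(c1OCc1ccccc1)C[C@H](C(C)O)[C@@H](c1ccc(OCc3ccccc3)c(OCc3ccccc3)c1)O2
F4 | step 8 | 1-[(2S,3S)-5,7-bis(benzyloxy)-2-(3,4-bis(benzyloxy)phenyl)-8-bromochroman-3-yl]ethanone | c1c(OCc3ccccc3)c(Br)c2c(c1OCc1ccccc1)C[C@H](C(C)=O)[C@@H](c1ccc(OCc3ccccc3)c(OCc3ccccc3)c1)O2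
F5 | step 8 | (2R,3S)-5,7-bis(benzyloxy)-2-[3,4-bis(benzyloxy)phenyl]-8-bromochroman-3-yl acetate | c1c(OCc3ccccc3)c(Br)c2c(c1OCc1ccccc1)C[C@H](OC(C)=O)[C@@H](c1ccc(OCc3ccccc3)c(OCc3ccccc3)c1)O2
F6 | step 12 | (2R,3S,4S)-5,7-bis(benzyloxy)-2-[3,4-bis(benzyloxy)phenyl]-8-bromo-4-(2-ethoxyethoxy)chroman-3-ol | c1ccccc1COc1cc(OCc3ccccc3)c2c(c1Br)O[C@H](c1ccc(OCc3ccccc3)c(OCc3ccccc3)c1)[C@@H](O)[C@H]2OCCOCC
F7 | step 12 | (2R,3S,4S)-5,7-bis(benzyloxy)-2-[3,4-bis(benzyloxy)phenyl]-6,8-dibromo-4-(2-ethoxyethoxy)chroman-3-ol | c1ccccc1COc1c(Br)c(OCc3ccccc3)c2c(c1Br)O[C@H](c1ccc(OCc3ccccc3)c(OCc3ccccc3)c1)[C@@H](O)[C@H]2OCCOCC
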